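**Retrosynthetic overview**
1. The target is reached by global O-debenzylation of tetrabenzyl ether 12; no ring is formed anywhere in the route, since both benzene rings come intact from the one benzylic bromide 1.
2. Key disconnection of 12: the C-4–C-5 bond of the undecan-4-yl chain (carbinol carbon to chain CH2) together with the acyl C–O bond, giving aroyl bromide 7, butanal 10 and terminal olefin 9.
3. Enabling feature: C-4 is an O-acylated carbinol carbon, bearing the benzoate oxygen and C=O of the 2,4-dioxygenated 6-undecylbenzene ring. Such a carbon arises from aldehyde plus acyl bromide as a racemic 1-bromoalkyl ester, whose weak C–Br bond gives an O-stabilised radical for enantioconvergent capture at a chiral nickel centre.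
4. 7 comes from undecylarene 3 by formylation, oxidation and bromide formation; 3 and 9 come from 1 by Cu-catalysed Grignard coupling.

Key step: step 6

Remark: the stereocentre is C-4 of the undecan-4-yl chain and is (R) by CIP (O > 7-arylheptyl > propyl > H).
Assumption: the Grignard reagents 2 and 8 are taken as purchasable ethereal solutions (8 is otherwise made from 6-bromohex-1-ene and Mg directly before use).
Assumption: the sense of induction of the bis(oxazoline) ligand in step 6 is assigned in a test run with both antipodes, and the antipode giving the (R)-ester is used.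

**Step 1**
Reactants: 1 3,5-bis(benzyloxy)benzyl bromide; 2 decylmagnesium bromide
Product: 3 1,3-bis(benzyloxy)-5-undecylbenzene
Conditions: Li2CuCl4 (cat.), THF, −78 → 0 °C, slow addition of 2
Reagents that add atoms: none
Why: Cu-catalysed sp3–sp3 Grignard cross-coupling (Kochi coupling) of a primary alkylmagnesium halide with a reactive benzylic bromide; the benzyl aryl ethers are inert.

**Step 2**
Reactants: 3 1,3-bis(benzyloxy)-5-undecylbenzene
Product: 5 2,4-bis(benzyloxy)-6-undecylbenzaldehyde, via aryl iminium chloride 4 (not isolated)
Conditions: POCl3, DMF, 0 → 40 °C; then H2O, 0 °C → rt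
Reagents that add atoms: N,N-dimethylformamide CN(C)C=O (formyl carbon; N-methyl groups of 4); water O (carbonyl oxygen of 5); phosphoryl chloride O=P(Cl)(Cl)Cl (chloride counter-ion of 4 only)
Why: Vilsmeier–Haack formylation of the electron-rich resorcinol diether should occur para to one benzyloxy group, at the ring position flanked by the alkyl chain and the other ether (the orcinol diether pattern), and not between the two bulky benzyloxy groups.

**Step 3**
Reactants: 5 2,4-bis(benzyloxy)-6-undecylbenzaldehyde
Product: 6 2,4-bis(benzyloxy)-6-undecylbenzoic acid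
Conditions: NaClO2, NaH2PO4, 2-methylbut-2-ene, t-BuOH/THF/H2O, 0 °C → rt
Reagents that add atoms: sodium chlorite [Na+].[O-]Cl=O
Why: Pinnick oxidation converts the hindered aryl aldehyde to the acid without touching the benzyl ethers, the olefin scavenger removing HOCl before it can chlorinate the electron-rich ring.

**Step 4**
Reactants: 6 2,4-bis(benzyloxy)-6-undecylbenzoic acid
Product: 7 2,4-bis(benzyloxy)-6-undecylbenzoyl bromide
Conditions: (COBr)2, DMF (cat.), CH2Cl2, 0 °C → rt, N2 sweep; concentrate, use crude
Reagents that add atoms: oxalyl bromide O=C(Br)C(=O)Br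
Why: Vilsmeier-type activation of the acid by oxalyl bromide/DMF (acyl halide formation) should give the acyl bromide, with only gases as by-products, so the crude material can be taken on directly.

**Step 5**
Reactants: 1 3,5-bis(benzyloxy)benzyl bromide; 8 hex-5-en-1-ylmagnesium bromide
Product: 9 1,3-bis(benzyloxy)-5-(hept-6-en-1-yl)benzene
Conditions: Li2CuCl4 (cat.), THF, −78 → 0 °C, slow addition of 8
Reagents that add atoms: none
Why: The same Cu-catalysed Kochi coupling as in step 1 joins the benzylic carbon to the hexenyl chain, and the remote terminal olefin is untouched by the organocopper species.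

**Step 6**
Reactants: 7 2,4-bis(benzyloxy)-6-undecylbenzoyl bromide; 10 butanal; 9 1,3-bis(benzyloxy)-5-(hept-6-en-1-yl)benzene
Product: 12 (4R)-11-[3,5-bis(benzyloxy)phenyl]undecan-4-yl 2,4-bis(benzyloxy)-6-undecylbenzoate, via racemic 1-bromobutyl ester 11 (not isolated)
Conditions: 7 + 10, neat (or minimal i-Pr2O), 0 °C → rt; then 9, NiBr2·glyme (cat.), chiral C2-symmetric bis(oxazoline) ligand (cat.), (EtO)3SiH, K3PO4·H2O, i-Pr2O/DMA, rt
Reagents that add atoms: none
Why: Butanal inserts into the acyl C–Br bond of 7 to give racemic 1-bromobutyl ester 11; a Ni(I) species abstracts bromine to give a planar α-acyloxyalkyl radical, while the chiral bis(oxazoline)Ni–H formed from silane and phosphate adds anti-Markovnikov to the terminal C=C of 9 to give a primary alkylnickel, which captures the radical and reductively eliminates the C-4–C-5 bond. The closest known reaction type is the Ni-catalysed enantioconvergent hydroalkylation of terminal olefins with racemic 1-bromoalkyl esters and a hydrosilane, including its four-component aldehyde/acyl bromide/olefin/silane form. No ring is closed. The C-4 stereocentre is set under catalyst control by the ligand at the radical-capture/reductive-elimination stage, both enantiomers of 11 converging through the common radical. The ligand tells the electrophile-derived propyl group from the olefin-derived 7-arylheptyl chain by origin and not by size, which matters because the two n-alkyl arms are sterically almost identical. The step needs linear Ni–H addition without chain walking and C–C coupling faster than reduction of the C–Br bond; the unactivated monosubstituted olefin, the oxygen-activated C–Br bond and the ester carbonyl as a ligating group should secure this, and the benzyl ethers are inert.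

**Step 7**
Reactants: 12 (4R)-11-[3,5-bis(benzyloxy)phenyl]undecan-4-yl 2,4-bis(benzyloxy)-6-undecylbenzoate
Product: 13 (4R)-11-(3,5-dihydroxyphenyl)undecan-4-yl 2,4-dihydroxy-6-undecylbenzoate
Conditions: H2 (1 atm), 10% Pd/C, EtOAc/EtOH, rt
Reagents that add atoms: none
Why: Catalytic hydrogenolysis cleaves the four benzyl aryl ethers, while the secondary alkyl ester has no benzylic C–O bond and the C-4 stereocentre is not touched.

**Compound list**
1 | 3,5-bis(benzyloxy)benzyl bromide | BrCc1cc(OCc2ccccc2)cc(OCc2ccccc2)c1 | starting material
2 | decylmagnesium bromide | CCCCCCCCCC[Mg]Br | starting material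
3 | 1,3-bis(benzyloxy)-5-undecylbenzene | CCCCCCCCCCCc1cc(OCc2ccccc2)cc(OCc2ccccc2)c1 | intermediate
4 | N-[2,4-bis(benzyloxy)-6-undecylbenzylidene]-N-methylmethanaminium chloride (aryl iminium chloride) | CCCCCCCCCCCc1cc(OCc2ccccc2)cc(OCc2ccccc2)c1C=[N+](C)C.[Cl-] | intermediate (not isolated)
5 | 2,4-bis(benzyloxy)-6-undecylbenzaldehyde | CCCCCCCCCCCc1cc(OCc2ccccc2)cc(OCc2ccccc2)c1C=O | intermediate
6 | 2,4-bis(benzyloxy)-6-undecylbenzoic acid | CCCCCCCCCCCc1cc(OCc2ccccc2)cc(OCc2ccccc2)c1C(=O)O | intermediate
7 | 2,4-bis(benzyloxy)-6-undecylbenzoyl bromide | CCCCCCCCCCCc1cc(OCc2ccccc2)cc(OCc2ccccc2)c1C(=O)Br | intermediate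
8 | hex-5-en-1-ylmagnesium bromide | C=CCCCC[Mg]Br | starting material
9 | 1,3-bis(benzyloxy)-5-(hept-6-en-1-yl)benzene | C=CCCCCCc1cc(OCc2ccccc2)cc(OCc2ccccc2)c1 | intermediate
10 | butanal | CCCC=O | starting material
11 | 1-bromobutyl 2,4-bis(benzyloxy)-6-undecylbenzoate (racemic) | CCCCCCCCCCCc1cc(OCc2ccccc2)cc(OCc2ccccc2)c1C(=O)OC(Br)CCC | intermediate (not isolated)
12 | (4R)-11-[3,5-bis(benzyloxy)phenyl]undecan-4-yl 2,4-bis(benzyloxy)-6-undecylbenzoate | CCCCCCCCCCCc1cc(OCc2ccccc2)cc(OCc2ccccc2)c1C(=O)O[C@H](CCC)CCCCCCCc1cc(OCc2ccccc2)cc(OCc2ccccc2)c1 | intermediate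
13 | (4R)-11-(3,5-dihydroxyphenyl)undecan-4-yl 2,4-dihydroxy-6-undecylbenzoate | CCCCCCCCCCCc1cc(O)cc(O)c1C(=O)O[C@H](CCC)CCCCCCCc1cc(O)cc(O)c1 | target

**Step count and risks**
Total steps: 7. Longest linear sequence: 6 (steps 1, 2, 3, 4, 6, 7).

Steps most likely to fail:

1. Step 6. Radical capture at nickel may be slow or unselective because the carbonyl of the 2,6-disubstituted, electron-rich aroyloxy group is twisted and shielded, so that reduction of the C–Br bond and erosion of enantioselectivity compete. The fallback sets out from 9, 10 and acid 6 and comes back at 12. The same four-component coupling would be run with commercial benzoyl bromide as a small auxiliary acyl group and the antipodal ligand. Through racemic 1-bromobutyl benzoate F1 this should give (4S)-11-[3,5-bis(benzyloxy)phenyl]undecan-4-yl benzoate F2. Methanolysis (K2CO3, MeOH) would give (4S)-11-[3,5-bis(benzyloxy)phenyl]undecan-4-ol F3. Mitsunobu esterification of F3 with acid 6 (PPh3, DIAD, toluene, 0 °C → rt) would then install the hindered aroyl group with inversion at C-4 and give 12.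

2. Step 4. The benzyl ether ortho to the carbonyl may be lost through the HBr that is set free, and the electron-rich aroyl bromide may decompose on concentration. The fallback sets out from acid 6 and butanal 10 and comes back at 12. Neutral chlorination of 6 with 1-chloro-N,N,2-trimethylprop-1-en-1-amine in CH2Cl2 would give 2,4-bis(benzyloxy)-6-undecylbenzoyl chloride F4. Its addition to 10 with catalytic ZnCl2 would give the isolable racemic 1-chlorobutyl 2,4-bis(benzyloxy)-6-undecylbenzoate F5. Halide exchange with NaI in acetone would give racemic 1-iodobutyl 2,4-bis(benzyloxy)-6-undecylbenzoate F6, which would be taken with 9 into the nickel stage of step 6 in place of 11 to give 12.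

3. Step 2. Formylation at the position flanked by the undecyl chain and a benzyloxy group may be sluggish, and forcing conditions may lead to attack between the two benzyloxy groups or to acid-mediated loss of a benzyl group. The fallback sets out from 3 and comes back at acid 6, so that step 3 is skipped. Bromination with NBS in MeCN at 0 °C would give 1,5-bis(benzyloxy)-2-bromo-3-undecylbenzene F7. Bromine–lithium exchange with n-BuLi in THF at −78 °C would give [2,4-bis(benzyloxy)-6-undecylphenyl]lithium F8, which would be carboxylated with CO2 and acidified (aq. HCl) to give 6.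

**Further compounds**
F1 | step 6 | 1-bromobutyl benzoate (racemic, formed in the flask) | CCCC(Br)OC(=O)c1ccccc1
F2 | step 6 | (4S)-11-[3,5-bis(benzyloxy)phenyl]undecan-4-yl benzoate | O=C(O[C@@H](CCC)CCCCCCCc1cc(OCc2ccccc2)cc(OCc2ccccc2)c1)c1ccccc1
F3 | step 6 | (4S)-11-[3,5-bis(benzyloxy)phenyl]undecan-4-ol | O[C@@H](CCC)CCCCCCCc1cc(OCc2ccccc2)cc(OCc2ccccc2)c1
F4 | step 4 | 2,4-bis(benzyloxy)-6-undecylbenzoyl chloride | CCCCCCCCCCCc1cc(OCc2ccccc2)cc(OCc2ccccc2)c1C(=O)Cl
F5 | step 4 | 1-chlorobutyl 2,4-bis(benzyloxy)-6-undecylbenzoate (racemic) | CCCCCCCCCCCc1cc(OCc2ccccc2)cc(OCc2ccccc2)c1C(=O)OC(Cl)CCC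
F6 | step 4 | 1-iodobutyl 2,4-bis(benzyloxy)-6-undecylbenzoate (racemic) | CCCCCCCCCCCc1cc(OCc2ccccc2)cc(OCc2ccccc2)c1C(=O)OC(I)CCC
F7 | step 2 | 1,5-bis(benzyloxy)-2-bromo-3-undecylbenzene | CCCCCCCCCCCc1cc(OCc2ccccc2)cc(OCc2ccccc2)c1Br
F8 | step 2 | [2,4-bis(benzyloxy)-6-undecylphenyl]lithium | CCCCCCCCCCCc1cc(OCc2ccccc2)cc(OCc2ccccc2)c1[Li]
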